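The route rests on disconnecting O1'–C2' of the second dihydrobenzofuran, which traces that ring back to the opened form of a trans-3,4-diaryl-dihydrocoumarin. The feature exploited is that C2' is benzylic to the para-oxygenated ring E and within five-ring reach of the ring D phenol oxygen on C7a': anodic two-electron oxidation of the C2' carboxylate expels CO2, and the phenol traps the resulting cation, closing the ring and fixing C2' trans to the ring B group on C3' in one operation. The precursor, held as its tetrabutylammonium carboxylate so that it cannot relactonise, already contains the finished (2S,3S) first dihydrobenzofuran, C3' set by rhodium-catalysed arylation of a ring D coumarin, and a ring D methyl ester.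

Key step: step 21

Remarks on the chemistry:
- Ring letters: A = 3,5-dioxygenated phenyl on C3; B = benzo ring of the first dihydrobenzofuran; D = benzo ring of the second; E = 4-oxygenated phenyl on C2'; F = 4-oxygenated phenyl of the styryl group; G = 4-hydroxy-3-methoxyphenyl on C2. MOM = methoxymethyl.
- Ar1 = (2S,3S)-3-[3,5-bis(methoxymethoxy)phenyl]-4-(methoxymethoxy)-2-[3-methoxy-4-(methoxymethoxy)phenyl]-2,3-dihydro-1-benzofuran-6-yl, the protected first dihydrobenzofuran attached through C6 of ring B.
- Assumption: the sense of induction in step 17 is taken to follow the model established for coumarin itself; if the substrate responds in the opposite sense, the antipodal ligand is used. The diene enantiomer in step 5 is the one that gives the configuration drawn.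
- The configuration at the carboxyl-bearing carbon of 27 and 28 is drawn as in the trans lactone, but it is inconsequential because this carbon becomes planar in step 21.
- The free hydroxy acid is never isolated, because it would relactonise. One equivalent of collidinium salt is added in step 21 as the proton source for the cathode, so that no strong base (and hence no easily oxidised phenoxide) builds up.

Step 1
Reactants: 1 5-chlororesorcinol
Product: 2 1-chloro-3,5-bis(methoxymethoxy)benzene
Conditions: MOMCl (2.5 equiv), i-Pr2NEt, CH2Cl2, 0 °C → rt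
Reagents that add atoms: chloromethyl methyl ether, COCCl
Why: Double O-alkylation of the phenols (MOM acetal protection) gives the single building block from which ring A and ring B are both drawn; no stereocentre is involved.

Step 2
Reactants: 2 1-chloro-3,5-bis(methoxymethoxy)benzene
Product: 3 [3,5-bis(methoxymethoxy)phenyl]boronic acid
Conditions: Pd(OAc)2 (2 mol %), XPhos (4 mol %), B2(OH)4, KOAc, EtOH, 80 °C
Reagents that add atoms: tetrahydroxydiboron, OB(O)B(O)O
Why: Miyaura borylation of an aryl chloride with a biarylphosphine–palladium catalyst gives the boronic acid directly, and the MOM acetals tolerate the weakly basic medium.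

Step 3
Reactants: 2 1-chloro-3,5-bis(methoxymethoxy)benzene
Product: 5 4-chloro-2,6-bis(methoxymethoxy)benzaldehyde, via aryllithium 4 (not isolated)
Conditions: n-BuLi, THF, 0 °C; DMF, −78 °C → rt; aq. NH4Cl
Reagents that add atoms: N,N-dimethylformamide, CN(C)C=O
Why: Directed ortho-metalation, in which the two MOM ethers jointly direct lithiation to the carbon between them (para to chlorine, so no aryne can arise), followed by formylation.

Step 4
Reactants: 5 4-chloro-2,6-bis(methoxymethoxy)benzaldehyde
Product: 6 5-chloro-1,3-bis(methoxymethoxy)-2-[(E)-2-nitroethenyl]benzene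
Conditions: MeNO2, NH4OAc, 95 °C
Reagents that add atoms: nitromethane, C[N+](=O)[O-]
Why: Henry condensation with dehydration in the same pot gives the conjugated (E)-nitroalkene, the thermodynamically preferred geometry.

Step 5
Reactants: 6 5-chloro-1,3-bis(methoxymethoxy)-2-[(E)-2-nitroethenyl]benzene; 3 [3,5-bis(methoxymethoxy)phenyl]boronic acid
Product: 7 (S)-2,2-diarylnitroethane
Conditions: [RhCl(C2H4)2]2 (2.5 mol %), cis-3,6-diphenyl-1,3a,4,6a-tetrahydropentalene (5.5 mol %, the antipode that gives the (S) product), KOH (0.5 equiv), dioxane/H2O (10:1), 40 °C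
Reagents that add atoms: none
Why: Hayashi–Miyaura rhodium/chiral-diene asymmetric 1,4-addition of an arylboronic acid to a β-aryl nitroalkene is an established route to 2,2-diarylnitroethanes, and ligand-controlled delivery of ring A to the Si face of C-β sets the future C3 as (S).

Step 6
Reactants: 7 (S)-2,2-diarylnitroethane
Product: 8 (S)-2,2-diarylacetic acid
Conditions: NaNO2, AcOH, DMSO, 35 °C
Reagents that add atoms: water, O
Why: Kornblum–Mioskowski conversion of the primary nitroalkane into the carboxylic acid (nitrosation to the nitrolic acid, then hydrolysis) runs in weakly acidic medium, so the adjacent diarylmethine centre is not deprotonated.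

Step 7
Reactants: 8 (S)-2,2-diarylacetic acid
Product: 9 (S)-2,2-diarylethanol
Conditions: BH3·SMe2, THF, 0 °C → rt; aq. work-up
Reagents that add atoms: none
Why: Borane reduction of the carboxylic acid is chemoselective and non-basic and turns the labile α-carbonyl position into a non-enolisable primary alcohol.

Step 8
Reactants: 9 (S)-2,2-diarylethanol
Product: 10 (S)-2,2-diarylacetaldehyde
Conditions: Dess–Martin periodinane, NaHCO3, CH2Cl2, 0 °C
Reagents that add atoms: none
Why: Dess–Martin oxidation under buffered neutral conditions gives the aldehyde, which is filtered cold and used at once so that its α-centre is not equilibrated through the enol.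

Step 9
Reactants: 11 4-bromo-2-methoxyphenol
Product: 12 4-bromo-2-methoxy-1-(methoxymethoxy)benzene
Conditions: MOMCl, i-Pr2NEt, CH2Cl2, 0 °C → rt
Reagents that add atoms: chloromethyl methyl ether, COCCl
Why: MOM protection (O-alkylation) of the phenol makes the ring G bromide compatible with magnesium insertion.

Step 10
Reactants: 12 4-bromo-2-methoxy-1-(methoxymethoxy)benzene; 10 (S)-2,2-diarylacetaldehyde
Product: 14 (2S)-1,2,2-triarylethanol as both C1 epimers, via arylmagnesium bromide 13 (not isolated)
Conditions: Mg, THF, 40 °C; then 10, THF, −78 °C; aq. NH4Cl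
Reagents that add atoms: none
Why: Grignard 1,2-addition to the aldehyde; the carbinol centre forms as a mixture that is immaterial because it is ionised in step 11, and aldehyde that is enolised by the reagent does not add, so the (S)-diarylmethine is carried through.

Step 11
Reactants: 14 (2S)-1,2,2-triarylethanol
Product: 15 (2S,3S)-6-chloro-3-(3,5-dihydroxyphenyl)-2-(4-hydroxy-3-methoxyphenyl)-2,3-dihydro-1-benzofuran-4-ol
Conditions: HCl (3 M in MeOH), THF, 0 → 40 °C, high dilution
Reagents that add atoms: none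
Why: Acidic methanolysis removes the five MOM groups and ionises the para-hydroxybenzylic carbinol, and a ring B phenol captures the cation in an SN1 cyclodehydration (5-exo closure); C2 is set trans to the ring A group under control of C3, the trans isomer also being the thermodynamic one.

Step 12
Reactants: 15 (2S,3S)-6-chloro tetraphenol
Product: 16 (2S,3S)-3-[3,5-bis(methoxymethoxy)phenyl]-6-chloro-4-(methoxymethoxy)-2-[3-methoxy-4-(methoxymethoxy)phenyl]-2,3-dihydro-1-benzofuran
Conditions: MOMCl (8 equiv), i-Pr2NEt, CH2Cl2, 0 → 40 °C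
Reagents that add atoms: chloromethyl methyl ether, COCCl
Why: Fourfold MOM protection (O-alkylation) with an amine base avoids a free para-phenoxide on ring G, which could open the benzylic ether.

Step 13
Reactants: 16 (2S,3S)-6-chloro tetra-MOM dihydrobenzofuran
Product: 17 Ar1-boronic acid
Conditions: Pd(OAc)2 (3 mol %), XPhos (6 mol %), B2(OH)4, KOAc, EtOH, 80 °C
Reagents that add atoms: tetrahydroxydiboron, OB(O)B(O)O
Why: Miyaura borylation of the unhindered aryl chloride on ring B gives the boronic acid needed for transmetalation to rhodium; neither stereocentre is touched.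

Step 14
Reactants: 18 methyl 4-bromo-3,5-dihydroxybenzoate
Product: 19 methyl 4-bromo-3-hydroxy-5-(methoxymethoxy)benzoate
Conditions: MOMCl (1.0 equiv), i-Pr2NEt, CH2Cl2, −20 → 0 °C
Reagents that add atoms: chloromethyl methyl ether, COCCl
Why: Statistical mono-O-alkylation of the symmetric diol gives the mono-MOM ether, the bis-ether and unreacted diol being separated and recycled.

Step 15
Reactants: 19 methyl 4-bromo-3-hydroxy-5-(methoxymethoxy)benzoate
Product: 20 methyl 3-hydroxy-4-[(E)-3-methoxy-3-oxoprop-1-en-1-yl]-5-(methoxymethoxy)benzoate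
Conditions: methyl acrylate, Pd(OAc)2 (5 mol %), P(o-tol)3, Et3N, DMF, 110 °C
Reagents that add atoms: methyl acrylate, C=CC(=O)OC
Why: Mizoroki–Heck reaction of the aryl bromide, activated by the para ester, gives the (E)-cinnamate.

Step 16
Reactants: 20 (E)-ortho-hydroxycinnamate
Product: 21 methyl 5-(methoxymethoxy)-2-oxo-2H-chromene-7-carboxylate
Conditions: n-Bu3P (20 mol %), MeOH, 65 °C
Reagents that add atoms: none
Why: Nucleophilic phosphine catalysis: reversible conjugate addition of the phosphine allows bond rotation, lactonisation and elimination, converting the (E)-ortho-hydroxycinnamate into the coumarin under neutral conditions.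

Step 17
Reactants: 17 Ar1-boronic acid; 21 methyl 5-(methoxymethoxy)-2-oxo-2H-chromene-7-carboxylate
Product: 22 methyl (4R)-4-Ar1-5-(methoxymethoxy)-2-oxo-3,4-dihydro-2H-chromene-7-carboxylate
Conditions: Rh(acac)(C2H4)2 (5 mol %), (R)-SEGPHOS (5.5 mol %), 21 (2 equiv), dioxane/H2O (10:1), 60 °C
Reagents that add atoms: none
Why: Hayashi–Miyaura rhodium/bisphosphine asymmetric conjugate arylation of a coumarin is a known entry to 4-arylchroman-2-ones, and the ligand delivers ring B to one face of C4 under catalyst control, setting the future C3' as (R) independently of the remote C2 and C3 centres.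

Step 18
Reactants: 23 4-bromophenol
Product: 24 1-bromo-4-(methoxymethoxy)benzene
Conditions: MOMCl, i-Pr2NEt, CH2Cl2, 0 °C → rt
Reagents that add atoms: chloromethyl methyl ether, COCCl
Why: MOM protection (O-alkylation) of the phenol gives the ring E electrophile.

Step 19
Reactants: 22 (4R)-4-aryl-dihydrocoumarin; 24 1-bromo-4-(methoxymethoxy)benzene
Product: 27 methyl (3R,4R)-4-Ar1-5-(methoxymethoxy)-3-[4-(methoxymethoxy)phenyl]-2-oxo-3,4-dihydro-2H-chromene-7-carboxylate, via lithium enolate 25 (not isolated), via chlorozinc enolate 26 (not isolated)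
Conditions: LiN(SiMe3)2, THF, −78 °C; ZnCl2, −78 °C → rt; Pd(dba)2 (5 mol %), P(t-Bu)3 (10 mol %), 24, rt → 50 °C
Reagents that add atoms: none
Why: Palladium-catalysed α-arylation of the lactone through its zinc enolate (Hartwig-type coupling) is mild enough for the aryl ester and the methyl benzoate, and ring E enters anti to the C4 substituent, the trans isomer also being the thermodynamic one.

Step 20
Reactants: 27 trans-3,4-diaryl-dihydrocoumarin
Product: 28 tetrabutylammonium (2R,3R)-3-Ar1-3-[2-hydroxy-4-(methoxycarbonyl)-6-(methoxymethoxy)phenyl]-2-[4-(methoxymethoxy)phenyl]propanoate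
Conditions: n-Bu4NOH (1.0 equiv, 40 % aq.), THF, 0 °C; evaporate, azeotrope with toluene
Reagents that add atoms: tetrabutylammonium hydroxide, CCCC[N+](CCCC)(CCCC)CCCC.[OH-]
Why: Saponification of the aryl ester (lactone) is far faster than that of the methyl benzoate, so one equivalent of hydroxide leaves the carboxylate as the only anionic site with the ring D phenol protonated, and as a salt the open form cannot relactonise.

Step 21
Reactants: 28 tetrabutylammonium carboxylate
Product: 30 methyl (2R,3R)-3-Ar1-4-(methoxymethoxy)-2-[4-(methoxymethoxy)phenyl]-2,3-dihydro-1-benzofuran-6-carboxylate, via C2' benzylic cation 29 (not isolated)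
Conditions: graphite anode, Pt cathode, undivided cell, constant current (ca. 3 mA cm−2, 2.2 F/mol), 2,4,6-collidine (1 equiv), 2,4,6-collidinium BF4 (1.1 equiv), n-Bu4NPF6 (0.1 M), 3 Å MS, CH2Cl2, rt
Reagents that add atoms: none
Why: The carboxylate of 28, the only anion present, is discharged at graphite in an overall two-electron process assisted by the electron-rich ring E, CO2 is lost and the para-oxybenzylic C2' cation 29 results. The closest known reaction type is the Hofer–Moest (non-Kolbe) anodic decarboxylation of α-aryl carboxylates with capture of the cation by a hydroxyl nucleophile, run here intramolecularly with a phenol. The ring D oxygen on C7a' attacks the trigonal C2' in a 5-exo-trig closure that forms O1'–C2' and the second dihydrofuran ring. The new C2' centre is controlled by the existing C3' centre, since oxygen adds to the face that places ring E anti to the ring B substituent, and the trans product is also the thermodynamic one should the benzylic C–O bond re-ionise. The step needs oxidation of the carboxylate in preference to the phenol and to rings G, A and B; this is secured by keeping the phenol protonated with the collidine/collidinium buffer (which also feeds hydrogen evolution at the cathode), by the ring D ester that raises the potential of the phenol, by the carbon anode at low current density, and by stopping near 2 F/mol.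

Step 22
Reactants: 30 hexa-MOM bis(dihydrobenzofuran) methyl ester
Product: 31 C6' benzylic alcohol
Conditions: i-Bu2AlH (3 equiv), CH2Cl2, −78 → −20 °C; aq. potassium sodium tartrate
Reagents that add atoms: none
Why: Hydride reduction of the methyl ester gives the benzylic alcohol, while MOM acetals and both dihydrofuran rings are inert to the reagent.

Step 23
Reactants: 31 C6' benzylic alcohol
Product: 32 C6' aldehyde
Conditions: MnO2 (20 equiv), CH2Cl2, rt
Reagents that add atoms: none
Why: MnO2 oxidises the benzylic alcohol selectively to the aldehyde under neutral heterogeneous conditions.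

Step 24
Reactants: 33 4-hydroxybenzyl alcohol
Product: 34 [4-(methoxymethoxy)phenyl]methanol
Conditions: MOMCl (1.05 equiv), K2CO3, acetone, 0 °C → rt
Reagents that add atoms: chloromethyl methyl ether, COCCl
Why: Chemoselective O-alkylation of the phenoxide, which forms under carbonate while the benzylic alcohol stays protonated.

Step 25
Reactants: 34 [4-(methoxymethoxy)phenyl]methanol
Product: 35 1-(bromomethyl)-4-(methoxymethoxy)benzene
Conditions: CBr4, PPh3, CH2Cl2, 0 °C
Reagents that add atoms: carbon tetrabromide, BrC(Br)(Br)Br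
Why: Appel bromination converts the benzylic alcohol into the bromide under neutral conditions that spare the MOM acetal.

Step 26
Reactants: 35 1-(bromomethyl)-4-(methoxymethoxy)benzene
Product: 36 diethyl {[4-(methoxymethoxy)phenyl]methyl}phosphonate
Conditions: P(OEt)3, 100 °C
Reagents that add atoms: triethyl phosphite, CCOP(OCC)OCC
Why: Michaelis–Arbuzov reaction of the reactive benzylic bromide gives the ring F phosphonate.

Step 27
Reactants: 32 C6' aldehyde; 36 diethyl {[4-(methoxymethoxy)phenyl]methyl}phosphonate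
Product: 38 hepta-O-MOM gnetin K, via potassium phosphonate carbanion 37 (not isolated)
Conditions: 36, KOt-Bu, THF, 0 °C; then 32, 0 °C → rt
Reagents that add atoms: none
Why: Horner–Wadsworth–Emmons olefination of an aryl aldehyde with a benzylphosphonate anion gives the (E)-stilbene, and the non-acidic C3 and C3' hydrogens are not touched by the base.

Step 28
Reactants: 38 hepta-O-MOM gnetin K
Product: 39 gnetin K
Conditions: HCl (3 M, aq.), MeOH/THF, 40 °C, argon, dark
Reagents that add atoms: none
Why: Acid-catalysed acetal exchange removes the seven MOM groups; both dihydrofurans are already the thermodynamic trans isomers, and the styryl group at C6' is too remote from any nucleophilic ring for acid-induced cyclisation.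

Compound list
1 | 5-chlorobenzene-1,3-diol (5-chlororesorcinol) | Oc1cc(O)cc(Cl)c1 | starting material
2 | 1-chloro-3,5-bis(methoxymethoxy)benzene | COCOc1cc(Cl)cc(OCOC)c1 | intermediate
3 | [3,5-bis(methoxymethoxy)phenyl]boronic acid | COCOc1cc(OCOC)cc(B(O)O)c1 | intermediate
4 | [4-chloro-2,6-bis(methoxymethoxy)phenyl]lithium | COCOc1cc(Cl)cc(OCOC)c1[Li] | intermediate
5 | 4-chloro-2,6-bis(methoxymethoxy)benzaldehyde | COCOc1cc(Cl)cc(OCOC)c1C=O | intermediate
6 | 5-chloro-1,3-bis(methoxymethoxy)-2-[(E)-2-nitroethenyl]benzene | COCOc1cc(Cl)cc(OCOC)c1/C=C/[N+](=O)[O-] | intermediate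
7 | 2-{(1S)-1-[3,5-bis(methoxymethoxy)phenyl]-2-nitroethyl}-5-chloro-1,3-bis(methoxymethoxy)benzene | [O-][N+](=O)C[C@@H](c1cc(OCOC)cc(OCOC)c1)c1c(OCOC)cc(Cl)cc1OCOC | intermediate
8 | (2S)-2-[3,5-bis(methoxymethoxy)phenyl]-2-[4-chloro-2,6-bis(methoxymethoxy)phenyl]acetic acid | OC(=O)[C@@H](c1cc(OCOC)cc(OCOC)c1)c1c(OCOC)cc(Cl)cc1OCOC | intermediate
9 | (2S)-2-[3,5-bis(methoxymethoxy)phenyl]-2-[4-chloro-2,6-bis(methoxymethoxy)phenyl]ethan-1-ol | OC[C@@H](c1cc(OCOC)cc(OCOC)c1)c1c(OCOC)cc(Cl)cc1OCOC | intermediate
10 | (2S)-2-[3,5-bis(methoxymethoxy)phenyl]-2-[4-chloro-2,6-bis(methoxymethoxy)phenyl]acetaldehyde | O=C[C@@H](c1cc(OCOC)cc(OCOC)c1)c1c(OCOC)cc(Cl)cc1OCOC | intermediate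
11 | 4-bromo-2-methoxyphenol | COc1cc(Br)ccc1O | starting material
12 | 4-bromo-2-methoxy-1-(methoxymethoxy)benzene | COCOc1ccc(Br)cc1OC | intermediate
13 | [3-methoxy-4-(methoxymethoxy)phenyl]magnesium bromide | COCOc1ccc([Mg]Br)cc1OC | intermediate
14 | (2S)-2-[3,5-bis(methoxymethoxy)phenyl]-2-[4-chloro-2,6-bis(methoxymethoxy)phenyl]-1-[3-methoxy-4-(methoxymethoxy)phenyl]ethan-1-ol, both C1 epimers | OC(c1ccc(OCOC)c(OC)c1)[C@@H](c1cc(OCOC)cc(OCOC)c1)c1c(OCOC)cc(Cl)cc1OCOC | intermediate
15 | (2S,3S)-6-chloro-3-(3,5-dihydroxyphenyl)-2-(4-hydroxy-3-methoxyphenyl)-2,3-dihydro-1-benzofuran-4-ol | COc1cc([C@H]2Oc3cc(Cl)cc(O)c3[C@@H]2c2cc(O)cc(O)c2)ccc1O | intermediate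
16 | (2S,3S)-3-[3,5-bis(methoxymethoxy)phenyl]-6-chloro-4-(methoxymethoxy)-2-[3-methoxy-4-(methoxymethoxy)phenyl]-2,3-dihydro-1-benzofuran | COc1cc([C@H]2Oc3cc(Cl)cc(OCOC)c3[C@@H]2c2cc(OCOC)cc(OCOC)c2)ccc1OCOC | intermediate
17 | {(2S,3S)-3-[3,5-bis(methoxymethoxy)phenyl]-4-(methoxymethoxy)-2-[3-methoxy-4-(methoxymethoxy)phenyl]-2,3-dihydro-1-benzofuran-6-yl}boronic acid (Ar1-boronic acid) | COc1cc([C@H]2Oc3cc(B(O)O)cc(OCOC)c3[C@@H]2c2cc(OCOC)cc(OCOC)c2)ccc1OCOC | intermediate
18 | methyl 4-bromo-3,5-dihydroxybenzoate | COC(=O)c1cc(O)c(Br)c(O)c1 | starting material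
19 | methyl 4-bromo-3-hydroxy-5-(methoxymethoxy)benzoate | COCOc1cc(C(=O)OC)cc(O)c1Br | intermediate
20 | methyl 3-hydroxy-4-[(E)-3-methoxy-3-oxoprop-1-en-1-yl]-5-(methoxymethoxy)benzoate | COCOc1cc(C(=O)OC)cc(O)c1/C=C/C(=O)OC | intermediate
21 | methyl 5-(methoxymethoxy)-2-oxo-2H-chromene-7-carboxylate | COCOc1cc(C(=O)OC)cc2oc(=O)ccc12 | intermediate
22 | methyl (4R)-4-Ar1-5-(methoxymethoxy)-2-oxo-3,4-dihydro-2H-chromene-7-carboxylate | COc1cc([C@H]2Oc3cc([C@H]4CC(=O)Oc5cc(C(=O)OC)cc(OCOC)c45)cc(OCOC)c3[C@@H]2c2cc(OCOC)cc(OCOC)c2)ccc1OCOC | intermediate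
23 | 4-bromophenol | Oc1ccc(Br)cc1 | starting material
24 | 1-bromo-4-(methoxymethoxy)benzene | COCOc1ccc(Br)cc1 | intermediate
25 | lithium enolate of lactone 22 | COc1cc([C@H]2Oc3cc([C@H]4C=C(O[Li])Oc5cc(C(=O)OC)cc(OCOC)c45)cc(OCOC)c3[C@@H]2c2cc(OCOC)cc(OCOC)c2)ccc1OCOC | intermediate
26 | chlorozinc enolate of lactone 22 | COc1cc([C@H]2Oc3cc([C@H]4C=C(O[Zn]Cl)Oc5cc(C(=O)OC)cc(OCOC)c45)cc(OCOC)c3[C@@H]2c2cc(OCOC)cc(OCOC)c2)ccc1OCOC | intermediate
27 | methyl (3R,4R)-4-Ar1-5-(methoxymethoxy)-3-[4-(methoxymethoxy)phenyl]-2-oxo-3,4-dihydro-2H-chromene-7-carboxylate (trans) | COc1cc([C@H]2Oc3cc([C@H]4[C@H](c5ccc(OCOC)cc5)C(=O)Oc5cc(C(=O)OC)cc(OCOC)c45)cc(OCOC)c3[C@@H]2c2cc(OCOC)cc(OCOC)c2)ccc1OCOC | intermediate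
28 | tetrabutylammonium (2R,3R)-3-Ar1-3-[2-hydroxy-4-(methoxycarbonyl)-6-(methoxymethoxy)phenyl]-2-[4-(methoxymethoxy)phenyl]propanoate (precursor of the key step) | COc1cc([C@H]2Oc3cc([C@H](c5c(OCOC)cc(C(=O)OC)cc5O)[C@@H](C(=O)[O-])c4ccc(OCOC)cc4)cc(OCOC)c3[C@@H]2c2cc(OCOC)cc(OCOC)c2)ccc1OCOC.CCCC[N+](CCCC)(CCCC)CCCC | intermediate
29 | C2' para-oxybenzylic cation from 28 | COc1cc([C@H]2Oc3cc([C@H](c5c(OCOC)cc(C(=O)OC)cc5O)[CH+]c4ccc(OCOC)cc4)cc(OCOC)c3[C@@H]2c2cc(OCOC)cc(OCOC)c2)ccc1OCOC | intermediate
30 | methyl (2R,3R)-3-Ar1-4-(methoxymethoxy)-2-[4-(methoxymethoxy)phenyl]-2,3-dihydro-1-benzofuran-6-carboxylate (product of the key step) | COc1cc([C@H]2Oc3cc([C@@H]4c5c(OCOC)cc(C(=O)OC)cc5O[C@H]4c4ccc(OCOC)cc4)cc(OCOC)c3[C@@H]2c2cc(OCOC)cc(OCOC)c2)ccc1OCOC | intermediate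
31 | {(2R,3R)-3-Ar1-4-(methoxymethoxy)-2-[4-(methoxymethoxy)phenyl]-2,3-dihydro-1-benzofuran-6-yl}methanol | COc1cc([C@H]2Oc3cc([C@@H]4c5c(OCOC)cc(CO)cc5O[C@H]4c4ccc(OCOC)cc4)cc(OCOC)c3[C@@H]2c2cc(OCOC)cc(OCOC)c2)ccc1OCOC | intermediate
32 | (2R,3R)-3-Ar1-4-(methoxymethoxy)-2-[4-(methoxymethoxy)phenyl]-2,3-dihydro-1-benzofuran-6-carbaldehyde | COc1cc([C@H]2Oc3cc([C@@H]4c5c(OCOC)cc(C=O)cc5O[C@H]4c4ccc(OCOC)cc4)cc(OCOC)c3[C@@H]2c2cc(OCOC)cc(OCOC)c2)ccc1OCOC | intermediate
33 | 4-(hydroxymethyl)phenol (4-hydroxybenzyl alcohol) | OCc1ccc(O)cc1 | starting material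
34 | [4-(methoxymethoxy)phenyl]methanol | COCOc1ccc(CO)cc1 | intermediate
35 | 1-(bromomethyl)-4-(methoxymethoxy)benzene | COCOc1ccc(CBr)cc1 | intermediate
36 | diethyl {[4-(methoxymethoxy)phenyl]methyl}phosphonate | CCOP(=O)(Cc1ccc(OCOC)cc1)OCC | intermediate
37 | potassium salt of the carbanion of phosphonate 36 | CCOP(=O)([CH-]c1ccc(OCOC)cc1)OCC.[K+] | intermediate
38 | hepta-O-MOM gnetin K, (2R,3R)-3-Ar1-4-(methoxymethoxy)-2-[4-(methoxymethoxy)phenyl]-6-{(E)-2-[4-(methoxymethoxy)phenyl]ethenyl}-2,3-dihydro-1-benzofuran | COc1cc([C@H]2Oc3cc([C@@H]4c5c(OCOC)cc(/C=C/c6ccc(OCOC)cc6)cc5O[C@H]4c4ccc(OCOC)cc4)cc(OCOC)c3[C@@H]2c2cc(OCOC)cc(OCOC)c2)ccc1OCOC | intermediate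
39 | gnetin K, (2S,3S,2'R,3'R) | COc1cc([C@H]2Oc3cc([C@@H]4c5c(O)cc(/C=C/c6ccc(O)cc6)cc5O[C@H]4c4ccc(O)cc4)cc(O)c3[C@@H]2c2cc(O)cc(O)c2)ccc1O | target

Total step count: 28. Longest linear sequence: 19 steps (1, 3–8, 10–13, 17, 19–23, 27, 28).

Steps most likely to fail

Step 21. What may go wrong: the anode may oxidise the electron-rich rings G and B or the ring D phenol in competition with the carboxylate, or the C2' cation may lose the C3' proton to give a triarylethene before the hindered phenol closes. Fallback, setting out from 28 and returning at 30: the phenol is masked and the decarboxylation is done with a chemical oxidant. Compound 28 is bis-silylated (TBSCl, imidazole, DMF) and the silyl ester hydrolysed on aqueous NaHCO3 work-up to the O-silylated hydroxy acid F1. Kochi-type oxidative decarboxylation with Pb(OAc)4 in benzene/AcOH at 60 °C gives the para-oxybenzylic acetate F2 as both C2' epimers. n-Bu4NF then frees the phenoxide, and a catalytic amount of camphorsulfonic acid in CH2Cl2 ionises the acetate and equilibrates any cis ether, so that the same SN1 closure gives trans 30.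

Step 17. What may go wrong: carbometalation at the peri-hindered C4 of the 5-alkoxycoumarin may be slow, so that protodeboronation of the limiting boronic acid 17 wins. Fallback, setting out from 17 and 21 and returning at 22: the C–C bond and the stereocentre are made in separate steps. Oxidative Heck arylation of 21 with 17 (Pd(OAc)2, 1,10-phenanthroline, O2, DMF, 80 °C), in which β-hydride elimination closes the cycle, gives the 4-aryl coumarin F3. Copper hydride asymmetric conjugate reduction (Cu(OAc)2, DTBM-SEGPHOS of the configuration that gives the (4R) product, (EtO)2MeSiH, t-BuOH, toluene) then sets C3'. The product is expected in part as the lactol F4, which Ag2CO3 on Celite in warm toluene returns to lactone 22.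

Step 19. What may go wrong: the aryl ester enolate may open to a ketene-phenoxide or self-condense faster than it transmetalates and couples at the hindered α-carbon. Fallback, setting out from 22 and returning at 28: the lactone is opened before arylation. Sodium 2-(trimethylsilyl)ethoxide (1 equiv, THF, −40 °C) followed by TBSCl gives the open 2-(trimethylsilyl)ethyl ester silyl ether F5. Hartwig–Buchwald α-arylation of this ordinary ester enolate (LiN(SiMe3)2, Pd(dba)2, P(t-Bu)3, 24, toluene, rt) gives the α-aryl ester F6. n-Bu4NF removes both silicon groups in one operation, and one equivalent of 2,4,6-collidinium BF4 reprotonates the phenoxide to give 28.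

Further compounds
F1 | step 21 | (2R,3R)-3-Ar1-3-[2-(tert-butyldimethylsilyloxy)-4-(methoxycarbonyl)-6-(methoxymethoxy)phenyl]-2-[4-(methoxymethoxy)phenyl]propanoic acid | COc1cc([C@H]2Oc3cc([C@H](c5c(OCOC)cc(C(=O)OC)cc5O[Si](C)(C)C(C)(C)C)[C@@H](C(=O)O)c4ccc(OCOC)cc4)cc(OCOC)c3[C@@H]2c2cc(OCOC)cc(OCOC)c2)ccc1OCOC
F2 | step 21 | (2R)-2-Ar1-2-[2-(tert-butyldimethylsilyloxy)-4-(methoxycarbonyl)-6-(methoxymethoxy)phenyl]-1-[4-(methoxymethoxy)phenyl]ethyl acetate, both C1 epimers | COc1cc([C@H]2Oc3cc([C@H](c5c(OCOC)cc(C(=O)OC)cc5O[Si](C)(C)C(C)(C)C)C(OC(C)=O)c4ccc(OCOC)cc4)cc(OCOC)c3[C@@H]2c2cc(OCOC)cc(OCOC)c2)ccc1OCOC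
F3 | step 17 | methyl 4-Ar1-5-(methoxymethoxy)-2-oxo-2H-chromene-7-carboxylate | COc1cc([C@H]2Oc3cc(-c4cc(=O)oc5cc(C(=O)OC)cc(OCOC)c45)cc(OCOC)c3[C@@H]2c2cc(OCOC)cc(OCOC)c2)ccc1OCOC
F4 | step 17 | methyl (4R)-4-Ar1-2-hydroxy-5-(methoxymethoxy)-3,4-dihydro-2H-chromene-7-carboxylate, both anomers | COc1cc([C@H]2Oc3cc([C@H]4CC(O)Oc5cc(C(=O)OC)cc(OCOC)c45)cc(OCOC)c3[C@@H]2c2cc(OCOC)cc(OCOC)c2)ccc1OCOC
F5 | step 19 | 2-(trimethylsilyl)ethyl (3R)-3-Ar1-3-[2-(tert-butyldimethylsilyloxy)-4-(methoxycarbonyl)-6-(methoxymethoxy)phenyl]propanoate | COc1cc([C@H]2Oc3cc([C@H](c5c(OCOC)cc(C(=O)OC)cc5O[Si](C)(C)C(C)(C)C)CC(=O)OCC[Si](C)(C)C)cc(OCOC)c3[C@@H]2c2cc(OCOC)cc(OCOC)c2)ccc1OCOC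
F6 | step 19 | 2-(trimethylsilyl)ethyl (3R)-3-Ar1-3-[2-(tert-butyldimethylsilyloxy)-4-(methoxycarbonyl)-6-(methoxymethoxy)phenyl]-2-[4-(methoxymethoxy)phenyl]propanoate, both C2 epimers | COc1cc([C@H]2Oc3cc([C@H](c5c(OCOC)cc(C(=O)OC)cc5O[Si](C)(C)C(C)(C)C)C(c4ccc(OCOC)cc4)C(=O)OCC[Si](C)(C)C)cc(OCOC)c3[C@@H]2c2cc(OCOC)cc(OCOC)c2)ccc1OCOC
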